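The easy step comes first: I follow one molecule of target and ask how long it stays target.

| flask | starting material | target | remark | time |
|---|---|---|---|---|
| amber | 0.10 M | 5 mM | run made earlier |  |
| grey | 0.050 M | 5 mM | run made earlier |  |
| red | 0.075 M | 5 mM | run made earlier |  |
| Sunday's | 0.10 M (fed, over 4.00 min) | 5.00 mM | a stirred flask in which starting material is dosed at a steady rate over 4.00 min without added volume, worked up at 4.0 min | 4.0 min |
| Thursday's | 0.10 M | 5.00 mM | a closed flask charged with all of it at once and left for 4.0 min | 4.0 min |
| Wednesday's | 0.10 M | 5.00 mM | one stirred flow tank at steady state, fed with the mixture as stated, mean residence time 4.0 min |  |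
| Tuesday's | 0.10 M | 5.00 mM | a single well-mixed tank run continuously and read at steady state, 12.0 min in it on average |  |

1. the set-up with the highest share of target in all that became target or over-reaction product or isomer of the product, at the outlet or at the end ("none" if the first two lie within 2 percentage points) (Sunday's / Thursday's / Wednesday's / Tuesday's / none)
2. share of target in all that became target or over-reaction product or isomer of the product, at the outlet or at the end, Sunday's
3. share of target in all that became target or over-reaction product or isomer of the product, at the outlet or at the end, Thursday's
4. share of target in all that became target or over-reaction product or isomer of the product, at the outlet or at the end, Wednesday's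
5. share of target in all that became target or over-reaction product or isomer of the product, at the outlet or at the end, Tuesday's

- the stated concentrations are those of everything mixed, before any reaction; amounts are the same in each set-up
- the analysis behind the earlier runs scatters by 0.5 percentage points, standard deviation
- the feed brings no volume worth counting
- the earlier runs were made in a closed, stirred flask

| run | time / min | target / % | over-reaction product / % | isomer of the product / % |
|---|---|---|---|---|
| amber | 0.200 | 95.5 | 3.5 | 4.4 |
| amber | 0.333 | 89.5 | 7.8 | 7.8 |
| amber | 0.667 | 72.5 | 16.4 | 15.6 |
| amber | 1.33 | 47.5 | 28.3 | 28.2 |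
| amber | 2.50 | 24.0 | 41.3 | 39.3 |
| grey | 0.200 | 78.2 | 3.3 | 2.3 |
| grey | 0.333 | 93.2 | 7.6 | 6.0 |
| grey | 0.667 | 78.8 | 16.0 | 15.5 |
| grey | 1.33 | 52.8 | 29.4 | 28.8 |
| grey | 2.50 | 26.3 | 44.3 | 39.3 |
| red | 0.200 | 90.7 | 2.9 | 3.5 |
| red | 0.333 | 91.5 | 7.1 | 7.2 |
| red | 0.667 | 74.5 | 16.2 | 15.8 |
| red | 1.33 | 49.6 | 28.8 | 28.9 |
| red | 2.50 | 24.9 | 42.4 | 39.4 |

(standard deviation of a reading: 0.5 percentage points)

I read the amber table downward. From 0.667 min to 2.50 min target falls from 72.5% to 24.0%, while over-reaction product climbs from 16.4% to 41.3% and isomer of the product from 15.6% to 39.3%. That fall gives a reading of L, the mean life of a target molecule at this two-way fork, 1.66 min. The same rows of the grey table, with half the starting material, read 1.67 min, so I treat the loss as first order. Even the grey run has its highest target reading at 0.333 min, which is shorter than L, so I count a molecule's age from its entry into the flask.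

A molecule of age a survives with chance exp(−a/L), and the share asked is that chance averaged over the ages in the vessel (the residence-time distribution). I take Thursday's flask as holding one age, which gives 8.96%. Sunday's dosing spreads ages evenly up to 4.00 min, which gives 37.8%. A tank has exponentially spread ages, so the chance is L/(L + τ), with τ the mean residence time: 29.3% for Wednesday's and 12.1% for Tuesday's.

The forecast names Sunday's, with 37% for Sunday's, 11.3% for Thursday's, 30% for Wednesday's and 14% for Tuesday's: “All stay ignited, since seed is fed. Dosing wins.” Its order is mine, but its Thursday's and Tuesday's values stand above my reckoning.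

The simulation gives Sunday's, with 37.0% for Sunday's, 11.1% for Thursday's, 30.0% for Wednesday's and 14.0% for Tuesday's.

    starting material + target → 2 target (k = 5.40 M⁻¹ s⁻¹)
    starting material → target (k = 2.30 × 10⁻⁵ s⁻¹)
    target ⇌ isomer of the product (K = 5.30, k = 0.00540 s⁻¹)
    target → over-reaction product (k = 0.00540 s⁻¹)
    starting material → decomposition product (k = 7.20 × 10⁻⁶ s⁻¹)

In Thursday's flask, starting material has a half-life of 2.4 s by the path from starting material + target to 2 target at 0.0922 min, against 2.1 min for target by its path to over-reaction product alone. At 4.00 min that flask holds 11.6% target and Sunday's holds 38.1%.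

The same flask as Thursday's, read at 1.0 min, is a second case: L gives 54.7% there. The computed share in that flask is 56.1%, above the 37.0% of Sunday's at 4.0 min.

The runs are simulated for an exercise; the scatter is artificial.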